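**Plan**

- Retrosynthesis: the (R)-lactol is traced back to the racemic lactol. The diaryl ether C–O bond between the ring A oxygen and ring B is cut next. Then three C–C bonds of ring A are cut together: phenol carbon to CH2O-bearing carbon, OMe carbon to the unsubstituted CH carbon, and phenol carbon to ester-bearing carbon. This leaves an aryl ester of a diazo enone and a 1-methoxyalkyne.
- Enabling feature: ring A is a pentasubstituted salicylate. Its oxygen-bearing carbon lies between the hydroxymethyl carbon and the ester carbonyl carbon, OMe is meta to that oxygen, and the one ring hydrogen sits between the OMe and CH3 carbons. A vinylketene and an alkoxyalkyne deliver exactly this pattern.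
- Forward: ring B is built as a bromo methoxyphthalide from 2-methylresorcinol by two directed metalations. Its 5-OH is acylated with (E)-3-methyl-4-oxopent-2-enoic acid, and diazo transfer gives the diazo ketone. The benzannulation then forms ring A with the depside ester already in place, copper closes the seven-membered dioxepinone, and acid unmasks the triol.
- Stereochemistry: the only stereocentre, the lactol carbon, is carried as a racemic methyl acetal. It is set (R) in the last two steps by catalyst-controlled acylative dynamic kinetic resolution and neutral enzymatic deacylation.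

Key step: step 12

Assumption: the lactol carbon is configurationally labile through ring–chain tautomerism, so the product must be kept cold, dry and free of acid or base; the acyl-transfer catalyst is used as the enantiomer that delivers the drawn ester, and its sense would be confirmed on racemate 28.

**Route**

Step 1
Reactants: 1 2-methylresorcinol
Product: 2 1,3-bis(methoxymethoxy)-2-methylbenzene
Conditions: MOMCl (2.5 equiv), iPr2NEt, CH2Cl2, 0 → 25 °C
Reagents that add atoms: chloromethyl methyl ether, COCCl
Why: O-alkylation of both phenols by the chloromethyl ether under amine base gives the bis-acetal, whose oxygen groups later direct metalation.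

Step 2
Reactants: 2 1,3-bis(methoxymethoxy)-2-methylbenzene
Product: 4 N,N-diethyl-2,4-bis(methoxymethoxy)-3-methylbenzamide, via aryllithium 3 (not isolated)
Conditions: n-BuLi, TMEDA, THF, 0 °C; then ClC(O)NEt2, −78 → 25 °C
Reagents that add atoms: diethylcarbamoyl chloride, CCN(CC)C(Cl)=O
Why: Directed ortho-metalation next to an OMOM group (the two such positions are equivalent) followed by acylation of the aryllithium with the carbamoyl chloride installs the tertiary amide.

Step 3
Reactants: 4 N,N-diethyl-2,4-bis(methoxymethoxy)-3-methylbenzamide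
Product: 6 N,N-diethyl-6-formyl-2,4-bis(methoxymethoxy)-3-methylbenzamide, via 6-lithio amide 5 (not isolated)
Conditions: s-BuLi, TMEDA, THF, −78 °C; then DMF, −78 → 0 °C; H2O
Reagents that add atoms: N,N-dimethylformamide, CN(C)C=O
Why: Second directed ortho-metalation in which the tertiary amide outranks OMOM as director, so the hydrogen next to the amide is removed and the aryllithium is formylated by DMF.

Step 4
Reactants: 6 N,N-diethyl-6-formyl-2,4-bis(methoxymethoxy)-3-methylbenzamide
Product: 8 rac-5,7-dihydroxy-3-methoxy-6-methylisobenzofuran-1(3H)-one, via hydroxyphthalide 7 (not isolated)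
Conditions: 3 M HCl, MeOH/H2O (4:1), 65 °C; evaporate; then MeOH, cat. H2SO4, 65 °C
Reagents that add atoms: methanol, CO; water, O
Why: Acid cleaves both MOM acetals, the hydrated aldehyde displaces diethylamine from the neighbouring amide (anchimerically assisted solvolysis to the 3-hydroxyphthalide), and Fischer-type pseudo-esterification in methanol gives the methyl acetal; the acetal carbon forms as a racemate and is reset in step 15.

Step 5
Reactants: 8 rac-5,7-dihydroxy-3-methoxy-6-methylisobenzofuran-1(3H)-one
Product: 9 rac-4-bromo-5,7-dihydroxy-3-methoxy-6-methylisobenzofuran-1(3H)-one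
Conditions: NBS (1.0 equiv), MeCN, 0 °C
Reagents that add atoms: N-bromosuccinimide, O=C1CCC(=O)N1Br
Why: Electrophilic aromatic bromination at the only free ring position, which is ortho to one phenol and para to the other.

Step 6
Reactants: 10 butane-2,3-dione (3 equiv); 11 tert-butyl (triphenylphosphoranylidene)acetate
Product: 12 tert-butyl (E)-3-methyl-4-oxopent-2-enoate
Conditions: CH2Cl2, 25 °C
Reagents that add atoms: none
Why: Wittig olefination of one carbonyl of the diketone with the ester-stabilised ylide should give the trisubstituted (E)-enoate with the acetyl group trans to the ester.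

Step 7
Reactants: 12 tert-butyl (E)-3-methyl-4-oxopent-2-enoate
Product: 13 (E)-3-methyl-4-oxopent-2-enoic acid
Conditions: CF3CO2H/CH2Cl2 (1:3), 0 → 25 °C
Reagents that add atoms: none
Why: Acidolysis of the tert-butyl ester with loss of isobutene frees the acid without disturbing the alkene geometry.

Step 8
Reactants: 13 (E)-3-methyl-4-oxopent-2-enoic acid; 9 rac-4-bromo-5,7-dihydroxy-3-methoxy-6-methylisobenzofuran-1(3H)-one
Product: 15 rac-4-bromo-7-hydroxy-3-methoxy-6-methyl-1-oxo-1,3-dihydroisobenzofuran-5-yl (E)-3-methyl-4-oxopent-2-enoate, via acid chloride 14 (not isolated)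
Conditions: (COCl)2, cat. DMF, CH2Cl2, 0 → 25 °C; evaporate; then 9, iPr2NEt (1.05 equiv), CH2Cl2, −20 °C
Reagents that add atoms: none
Why: Phenol acylation by an acid chloride in which one equivalent of amine ionises only the more acidic 5-OH (para to the lactone carbonyl, ortho to bromine), while the 7-OH is held in a hydrogen bond to the lactone carbonyl, as in the 4-O-selective acylation of 2,4-dihydroxybenzoates.

Step 9
Reactants: 15 rac-4-bromo-7-hydroxy-3-methoxy-6-methyl-1-oxo-1,3-dihydroisobenzofuran-5-yl (E)-3-methyl-4-oxopent-2-enoate
Product: 16 rac-4-bromo-3-methoxy-7-(methoxymethoxy)-6-methyl-1-oxo-1,3-dihydroisobenzofuran-5-yl (E)-3-methyl-4-oxopent-2-enoate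
Conditions: MOMCl, iPr2NEt, CH2Cl2, 40 °C
Reagents that add atoms: chloromethyl methyl ether, COCCl
Why: O-alkylation of the remaining chelated phenol under non-nucleophilic amine base, which spares the aryl ester and the enone and gives a group that falls off in the final acid step.

Step 10
Reactants: 16 rac-4-bromo-3-methoxy-7-(methoxymethoxy)-6-methyl-1-oxo-1,3-dihydroisobenzofuran-5-yl (E)-3-methyl-4-oxopent-2-enoate
Product: 18 rac-4-bromo-3-methoxy-7-(methoxymethoxy)-6-methyl-1-oxo-1,3-dihydroisobenzofuran-5-yl (E)-5-diazo-3-methyl-4-oxopent-2-enoate, via trifluoroacetyl diketone 17 (not isolated)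
Conditions: LiN(SiMe3)2, THF, −78 °C; CF3CO2CH2CF3, −78 °C; cold 5% aq. HCl wash; then MeSO2N3, Et3N, H2O (1 equiv), MeCN, 25 °C
Reagents that add atoms: methanesulfonyl azide, CS(=O)(=O)N=[N+]=[N-]
Why: Detrifluoroacetylative diazo transfer: kinetic enolisation of the methyl ketone, Claisen trifluoroacetylation and Regitz-type diazo transfer with loss of the trifluoroacetyl group is the established route to diazo enones and avoids diazomethane, which would add across the electron-poor alkene.

Step 11
Reactants: 19 chloroacetaldehyde dimethyl acetal
Product: 22 1-methoxy-3-(triisopropylsilyloxy)prop-1-yne, via lithium methoxyacetylide 20 (not isolated), via lithium alkoxide 21 (not isolated)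
Conditions: LiNEt2 (3 equiv, from Et2NH and n-BuLi), THF, 0 °C; (CH2O)n, −78 → 25 °C; then TIPSCl (2.2 equiv), DMF, 25 °C
Reagents that add atoms: formaldehyde (as paraformaldehyde), C=O; chlorotriisopropylsilane, CC(C)[Si](Cl)(C(C)C)C(C)C
Why: Twofold elimination and deprotonation of the chloroacetal by the lithium amide gives the methoxyacetylide, which adds to formaldehyde; the alkoxide is silylated in the same flask so the acid-sensitive propargylic alcohol is never isolated (the second equivalent of silyl chloride is taken up by LiOMe).

Step 12
Reactants: 18 diazo ketone aryl ester; 22 1-methoxy-3-(triisopropylsilyloxy)prop-1-yne (2 equiv)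
Product: 26 rac-4-bromo-3-methoxy-7-(methoxymethoxy)-6-methyl-1-oxo-1,3-dihydroisobenzofuran-5-yl 2-hydroxy-4-methoxy-6-methyl-3-[(triisopropylsilyloxy)methyl]benzoate, via vinylketene 23 (not isolated), via cyclobutenone 24 (not isolated), via dienylketene 25 (not isolated)
Conditions: ClCH2CH2Cl, hν (365 nm), 25 °C; then 80 °C
Reagents that add atoms: none
Why: Light-induced Wolff rearrangement of 18 gives vinylketene 23, whose carbonyl carbon is attacked by the silyloxymethyl-bearing carbon of the ynol ether while the methoxy-bearing carbon bonds to the ketene CH carbon, closing cyclobutenone 24 by a ketene–alkyne (2+2) cycloaddition. On warming, 24 opens in a reversible 4π electrocyclic step to dienylketene 25, which closes and tautomerises to the phenol. The closest known reaction is the Danheiser benzannulation of diazo enones with alkoxyalkynes. Ring A closes by a thermal disrotatory six-electron electrocyclisation that joins the ketene carbon to the ester-bearing alkene terminus, after the four-membered ring has formed and opened. No stereocentre is created: the sp3 ring carbon of 24 is lost on aromatisation and the acetal carbon stays racemic. The step needs (2+2) regioselectivity, secured by the polarisation of the ynol ether (nucleophilic at the carbon remote from oxygen) against the electrophilic ketene carbon; the (E)-alkene keeps the ester carbonyl away from the ketene and places hydrogen inward in the ring closure, excess alkyne outruns acylation of the product phenol, and 365 nm light leaves the aryl bromide untouched.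

Step 13
Reactants: 26 bromo depside
Product: 27 protected depsidone (racemic; ring A CH2OSi(iPr)3, ring B OMOM and 3-methoxyphthalide)
Conditions: CuI (20 mol %), N,N-dimethylglycine (40 mol %), Cs2CO3, 1,4-dioxane, 90 °C
Reagents that add atoms: none
Why: Intramolecular Ullmann diaryl ether synthesis: monovalent copper with an amino acid ligand couples the ring A phenoxide with the ring B bromide and closes the seven-membered dioxepinone ring, a weakly polar solvent being chosen to hold back ester cleavage and ipso substitution.

Step 14
Reactants: 27 protected depsidone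
Product: 28 rac-cryptostictic acid (racemic lactol)
Conditions: CF3CO2H/H2O/THF (2:1:2), 45 °C
Reagents that add atoms: water, O
Why: Aqueous acid hydrolysis removes the MOM acetal, the silyl ether and the methyl pseudo-ester in one operation; the lactol forms as a racemate because its carbon equilibrates through the ring-opened aldehyde acid.

Step 15
Reactants: 28 rac-cryptostictic acid
Product: 29 (R)-cryptostictic acid tris(propanoate)
Conditions: (EtCO)2O (4 equiv), 2-phenyl-2,3-dihydrobenzo[d]imidazo[2,1-b]thiazole (10 mol %, handedness selected for the (R)-acylal), iPr2NEt, CHCl3, 0 °C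
Reagents that add atoms: propanoic anhydride, CCC(=O)OC(=O)CC
Why: Acylative dynamic kinetic resolution: the lactol enantiomers interconvert through the ring-opened aldehyde carboxylate under the amine base while the chiral isothiourea acyl-transfer catalyst acylates one of them faster, so the (R)-acylal is set by the catalyst; the primary alcohol and the phenol are acylated without stereochemical consequence.

Step 16
Reactants: 29 (R)-cryptostictic acid tris(propanoate)
Product: 30 (R)-cryptostictic acid (CNP0367167.1)
Conditions: Burkholderia cepacia lipase (immobilised), n-BuOH, dry t-BuOMe, 30 °C; filter, evaporate cold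
Reagents that add atoms: none
Why: Lipase-catalysed transesterification to butanol in a dry neutral medium cleaves the acyl–oxygen bonds only, so the C–O bond at the lactol carbon is untouched and (R) is retained, and the enzyme is chosen to accept the (R)-acylal.

**Compound list**

1 | 2-methylresorcinol | Cc1c(O)cccc1O | starting material
2 | 1,3-bis(methoxymethoxy)-2-methylbenzene | COCOc1cccc(OCOC)c1C | intermediate
3 | 2,4-bis(methoxymethoxy)-3-methylphenyllithium (formed in situ) | [Li]c1ccc(OCOC)c(C)c1OCOC | intermediate
4 | N,N-diethyl-2,4-bis(methoxymethoxy)-3-methylbenzamide | CCN(CC)C(=O)c1ccc(OCOC)c(C)c1OCOC | intermediate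
5 | N,N-diethyl-6-lithio-2,4-bis(methoxymethoxy)-3-methylbenzamide (formed in situ) | [Li]c1cc(OCOC)c(C)c(OCOC)c1C(=O)N(CC)CC | intermediate
6 | N,N-diethyl-6-formyl-2,4-bis(methoxymethoxy)-3-methylbenzamide | CCN(CC)C(=O)c1c(C=O)cc(OCOC)c(C)c1OCOC | intermediate
7 | rac-3,5,7-trihydroxy-6-methylisobenzofuran-1(3H)-one (formed in situ) | OC1OC(=O)c2c(O)c(C)c(O)cc21 | intermediate
8 | rac-5,7-dihydroxy-3-methoxy-6-methylisobenzofuran-1(3H)-one | COC1OC(=O)c2c(O)c(C)c(O)cc21 | intermediate
9 | rac-4-bromo-5,7-dihydroxy-3-methoxy-6-methylisobenzofuran-1(3H)-one | COC1OC(=O)c2c(O)c(C)c(O)c(Br)c21 | intermediate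
10 | butane-2,3-dione | CC(=O)C(C)=O | starting material
11 | tert-butyl (triphenylphosphoranylidene)acetate | CC(C)(C)OC(=O)C=P(c1ccccc1)(c1ccccc1)c1ccccc1 | starting material
12 | tert-butyl (E)-3-methyl-4-oxopent-2-enoate | CC(=O)/C(C)=C/C(=O)OC(C)(C)C | intermediate
13 | (E)-3-methyl-4-oxopent-2-enoic acid | CC(=O)/C(C)=C/C(=O)O | intermediate
14 | (E)-3-methyl-4-oxopent-2-enoyl chloride (formed in situ) | CC(=O)/C(C)=C/C(=O)Cl | intermediate
15 | rac-4-bromo-7-hydroxy-3-methoxy-6-methyl-1-oxo-1,3-dihydroisobenzofuran-5-yl (E)-3-methyl-4-oxopent-2-enoate | CC(=O)/C(C)=C/C(=O)Oc1c(C)c(O)c2C(=O)OC(OC)c2c1Br | intermediate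
16 | rac-4-bromo-3-methoxy-7-(methoxymethoxy)-6-methyl-1-oxo-1,3-dihydroisobenzofuran-5-yl (E)-3-methyl-4-oxopent-2-enoate | CC(=O)/C(C)=C/C(=O)Oc1c(C)c(OCOC)c2C(=O)OC(OC)c2c1Br | intermediate
17 | aryl (E)-6,6,6-trifluoro-3-methyl-4,6-dioxohex-2-enoate, aryl as in 16 (formed in situ) | O=C(CC(=O)/C(C)=C/C(=O)Oc1c(C)c(OCOC)c2C(=O)OC(OC)c2c1Br)C(F)(F)F | intermediate
18 | rac-4-bromo-3-methoxy-7-(methoxymethoxy)-6-methyl-1-oxo-1,3-dihydroisobenzofuran-5-yl (E)-5-diazo-3-methyl-4-oxopent-2-enoate | [N-]=[N+]=CC(=O)/C(C)=C/C(=O)Oc1c(C)c(OCOC)c2C(=O)OC(OC)c2c1Br | intermediate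
19 | chloroacetaldehyde dimethyl acetal | COC(CCl)OC | starting material
20 | lithium methoxyacetylide (formed in situ) | [Li]C#COC | intermediate
21 | lithium 3-methoxyprop-2-yn-1-olate (formed in situ) | [Li]OCC#COC | intermediate
22 | 1-methoxy-3-(triisopropylsilyloxy)prop-1-yne | COC#CCO[Si](C(C)C)(C(C)C)C(C)C | intermediate
23 | vinylketene: aryl (E)-3-methyl-5-oxopenta-2,4-dienoate, aryl as in 16 (formed in situ) | O=C=C/C(C)=C/C(=O)Oc1c(C)c(OCOC)c2C(=O)OC(OC)c2c1Br | intermediate
24 | cyclobutenone: aryl (E)-3-[2-methoxy-4-oxo-3-(triisopropylsilyloxymethyl)cyclobut-2-en-1-yl]but-2-enoate, mixture of diastereomers (formed in situ) | O=C1C(CO[Si](C(C)C)(C(C)C)C(C)C)=C(OC)C1/C(C)=C/C(=O)Oc1c(C)c(OCOC)c2C(=O)OC(OC)c2c1Br | intermediate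
25 | dienylketene: aryl 5-methoxy-3-methyl-7-oxo-6-(triisopropylsilyloxymethyl)hepta-2,4,6-trienoate, ketene carbon and ester-bearing alkene cis across the central C=C (formed in situ) | O=C=C(CO[Si](C(C)C)(C(C)C)C(C)C)/C(OC)=C\C(C)=C\C(=O)Oc1c(C)c(OCOC)c2C(=O)OC(OC)c2c1Br | intermediate
26 | rac-4-bromo-3-methoxy-7-(methoxymethoxy)-6-methyl-1-oxo-1,3-dihydroisobenzofuran-5-yl 2-hydroxy-4-methoxy-6-methyl-3-[(triisopropylsilyloxy)methyl]benzoate | COc1cc(C)c(C(=O)Oc2c(C)c(OCOC)c3C(=O)OC(OC)c3c2Br)c(O)c1CO[Si](C(C)C)(C(C)C)C(C)C | intermediate
27 | protected depsidone, racemic (ring A: OMe, CH3, CH2OSi(iPr)3; ring B: CH3, OMOM, fused 3-methoxyphthalide) | COc1cc(C)c2c(c1CO[Si](C(C)C)(C(C)C)C(C)C)Oc1c(c(C)c(OCOC)c3c1C(OC)OC3=O)OC2=O | intermediate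
28 | rac-cryptostictic acid | COc1cc(C)c2c(c1CO)Oc1c(c(C)c(O)c3c1C(O)OC3=O)OC2=O | intermediate
29 | (R)-cryptostictic acid tris(propanoate) (benzylic, phenolic and lactol oxygens acylated) | COc1cc(C)c2c(c1COC(=O)CC)Oc1c(c(C)c(OC(=O)CC)c3c1[C@H](OC(=O)CC)OC3=O)OC2=O | intermediate
30 | (R)-cryptostictic acid, CNP0367167.1 | COc1cc(C)c2c(c1CO)Oc1c(c(C)c(O)c3c1[C@H](O)OC3=O)OC2=O | target

**Step count and risks**

Total step count: 16. Longest linear sequence: 13 steps (steps 1–5, 8–10, 12–16).

Steps most likely to fail:

Step 12. The light may isomerise the enone to the (Z)-form before nitrogen is lost, after which the ketene is captured by its own cis ester carbonyl instead of the alkyne. The product phenol may also be acylated by ketene, and the C–Br bond may be photolysed. Fallback: setting out from 18, ketene formation is separated from light. Wolff rearrangement with PhCO2Ag and Et3N in THF/H2O at 25 °C in the dark gives the homologous (E)-pent-3-enoic acid half ester F1. 1-Chloro-N,N,2-trimethylprop-1-en-1-amine in CH2Cl2 at 0 °C converts it into the acid chloride F2. Slow addition of iPr2NEt to F2 and 22 in toluene at 80 °C dehydrochlorinates F2 to the same vinylketene 23, at which point the route is rejoined and continues through 24 and 25 to 26.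

Step 13. The ring A phenoxide may attack the ester-bearing carbon of ring B at its ipso position (Smiles rearrangement, favoured because that carbon is para to the lactone carbonyl). Carbonate may cleave the aryl ester, or the doubly ortho-substituted bromide may be reduced instead of coupled. Fallback: setting out from 26, Miyaura borylation with PdCl2(dppf) (dppf = 1,1′-bis(diphenylphosphino)ferrocene), bis(pinacolato)diboron and KOAc in 1,4-dioxane at 85 °C gives the pinacol boronate depside F3. This is closed by oxidative Chan–Lam etherification with Cu(OAc)2, pyridine and 4 Å molecular sieves in CH2Cl2 under air at 25 °C, without carbonate base and without heat, returning to the route at 27.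

Step 16. The enzyme may not turn over the hindered aryl propanoate beside the lactone carbonyl, and the long exposure would let the liberated lactol epimerise through ring opening. Fallback: setting out from 28, the acylation is done enzymatically with the same lipase and vinyl propanoate in toluene at 40 °C with a trace of Et3N. This leaves the phenol untouched and gives, with in situ racemisation of the lactol, the (R)-bis(propanoate) F4. Its two unhindered esters are then removed by the butanol transesterification with the same enzyme, arriving at 30.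

**Further compounds**

F1 | step 12 | (E)-5-[(rac-4-bromo-3-methoxy-7-(methoxymethoxy)-6-methyl-1-oxo-1,3-dihydroisobenzofuran-5-yl)oxy]-3-methyl-5-oxopent-3-enoic acid | OC(=O)C/C(C)=C/C(=O)Oc1c(C)c(OCOC)c2C(=O)OC(OC)c2c1Br
F2 | step 12 | acid chloride of F1 | ClC(=O)C/C(C)=C/C(=O)Oc1c(C)c(OCOC)c2C(=O)OC(OC)c2c1Br
F3 | step 13 | pinacol boronate depside (Bpin in place of Br in 26) | COc1cc(C)c(C(=O)Oc2c(C)c(OCOC)c3C(=O)OC(OC)c3c2B4OC(C)(C)C(C)(C)O4)c(O)c1CO[Si](C(C)C)(C(C)C)C(C)C
F4 | step 16 | (R)-cryptostictic acid bis(propanoate) (benzylic and lactol oxygens acylated, phenol free) | COc1cc(C)c2c(c1COC(=O)CC)Oc1c(c(C)c(O)c3c1[C@H](OC(=O)CC)OC3=O)OC2=O
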